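## Retrosynthetic overview
1. Target **14** comes from acetylation of epoxy-enol **13**. **13** comes from an iodide-mediated anodic (electrochemical) dehydrogenative Darzens-type closure of β-hydroxy enone **12**, which forms the oxirane and the quaternary C-6 centre.
2. **12** comes from the cyclohexenone **11**, made by RCM of an isopropenyl carbinol and a vinyl ketone, followed by TBS removal.
3. The RCM precursor **10** comes from Weinreb amide **5**: oxidise to aldehyde **6**, then Felkin-type isopropenyl addition, then vinyl addition.
4. **5** comes from trans-α-farnesylation of silyl-protected (S)-3-hydroxy-γ-butyrolactone (**1**, from L-malic acid).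
5. Rings form in this order: cyclohexenone (step 7), then epoxide (step 9).

Assumptions:
- The C-6 centre created in step 2 is transient and is erased in step 9.
- The Felkin (anti) diastereomer from step 5 is obtained at roughly 4:1 and separated by chromatography.
- (E,E)-Farnesyl bromide is commercial.
- Carbon numbering in the text: cyclohexenone C-1 (C=O), C-2 (=CH), C-3 (C–Me), C-4 (CH–O), C-5 (CH–O), C-6 (farnesyl-bearing).

## Route

**Step 1**
Reactants: **1** (S)-3-hydroxy-γ-butyrolactone
Product: **2** (S)-4-(tert-butyldimethylsilyloxy)oxolan-2-one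
Conditions: TBSCl, imidazole, DMF, 0 °C → rt
Reagents that add atoms: tert-butyldimethylsilyl chloride, CC(C)(C)[Si](C)(C)Cl
Why: Silylation of the secondary alcohol leaves the only bought stereocentre untouched and gives a bulky non-chelating group for the later Felkin addition.

**Step 2**
Reactants: **2**; **3** (E,E)-farnesyl bromide
Product: **4** trans-3-farnesyl-4-(TBSO)oxolan-2-one
Conditions: LDA, THF, −78 °C; then **3**, DMPU, −78 → −40 °C
Reagents that add atoms: none (farnesyl bromide is reactant **3**)
Why: Enolate SN2 alkylation occurs anti to the OTBS group (trans lactone); this new centre is transient and is erased in step 9.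

**Step 3**
Reactants: **4**
Product: **5** Weinreb amide with free primary alcohol: N-methoxy-N-methyl-2-farnesyl-3-(TBSO)-4-hydroxybutanamide
Conditions: MeNH(OMe)·HCl, iPrMgCl, THF, −20 → 0 °C
Reagents that add atoms: N,O-dimethylhydroxylamine, CONC
Why: Weinreb-type lactone opening releases the C-4 carbinol as a primary alcohol and leaves both stereocentres unchanged.

**Step 4**
Reactants: **5**
Product: **6** α-silyloxy aldehyde
Conditions: Dess–Martin periodinane, NaHCO3, CH2Cl2, 0 °C → rt
Reagents that add atoms: none
Why: Mild oxidation of the primary alcohol preserves the α-silyloxy stereocentre and the alkenes.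

**Step 5**
Reactants: **6**; **7** isopropenylmagnesium bromide (C=C(C)[Mg]Br)
Product: **8** anti-allylic alcohol
Conditions: **7**, THF, −78 °C; chromatographic separation of diastereomers
Reagents that add atoms: none (**7** is the reactant)
Why: Non-chelated Felkin–Anh addition to the α-OTBS aldehyde gives the 1,2-anti diol pattern, which becomes the ring-cis C-4 / C-5 relationship, so C-4 is controlled by the bought C-5 centre.

**Step 6**
Reactants: **8**; **9** vinylmagnesium bromide (C=C[Mg]Br)
Product: **10** vinyl ketone
Conditions: **9** (3.5 equiv), THF, 0 °C, 2 h; then aq. NH4Cl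
Reagents that add atoms: none (**9** is the reactant)
Why: The stable Weinreb tetrahedral intermediate gives the ketone only on work-up, so no over-addition occurs; the free OH is protected in situ as its magnesium alkoxide.

**Step 7**
Reactants: **10**
Product: **11** 4-hydroxy-3-methyl-5-(TBSO)-6-farnesylcyclohex-2-en-1-one
Conditions: Hoveyda–Grubbs II (5 mol%), toluene (0.005 M), 60 °C
Reagents that add atoms: none (ethylene is lost)
Why: Ring-closing metathesis of the isopropenyl and vinyl-ketone termini forms the trisubstituted enone; no stereocentre is touched.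

**Step 8**
Reactants: **11**
Product: **12** 4,5-dihydroxy-3-methyl-6-farnesylcyclohex-2-en-1-one
Conditions: HF·pyridine, pyridine, THF, 0 °C → rt
Reagents that add atoms: none
Why: Acidic, non-basic desilylation avoids E1cB loss of the β-oxygen.

**Step 9**
Reactants: **12**
Product: **13** epoxy-enol (target without the acetyl group)
Conditions: nBu4NI (0.3 equiv), MeCN/MeOH 9:1, undivided cell, graphite(+)/Pt(−), constant current 3 mA, rt, ~2.5 F/mol
Reagents that add atoms: none (H2 is evolved)
Why: Proposed new method: anodic I⁻ → I2 iodinates the C-6 enol of the β-hydroxy enone, and the C-5 alkoxide, formed by cathodic MeOH reduction, displaces the tertiary α-iodide in a 3-exo-tet closure. The mechanism follows halohydrin (Darzens-type) epoxide closure combined with mediator-based anodic α-iodination of ketones, with net loss of H2 and catalytic iodide. The α-iodide epimers equilibrate through the enol, so only the one anti to the C-5 oxygen closes. The epoxide oxygen therefore stays on the C-5 face and the farnesyl group ends up on the opposite face, which sets the quaternary centre, and C-4–OH ends up cis to the epoxide. The iodide mediator oxidises at a much lower potential than the farnesyl alkenes, so they are not attacked.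

**Step 10**
Reactants: **13**
Product: **14** target
Conditions: Ac2O, pyridine, DMAP (cat.), CH2Cl2, 0 °C
Reagents that add atoms: acetic anhydride, CC(=O)OC(C)=O
Why: Acylation of the only free (allylic secondary) hydroxyl leaves the epoxide and all stereocentres unchanged.

## Compound list
1 | (S)-3-hydroxy-γ-butyrolactone | O[C@H]1CC(=O)OC1 | starting material
2 | (S)-4-(TBSO)oxolan-2-one | CC(C)(C)[Si](C)(C)O[C@H]1CC(=O)OC1 | intermediate
3 | (E,E)-farnesyl bromide | BrC/C=C(\C)CC/C=C(\C)CCC=C(C)C | starting material
4 | trans-3-farnesyl-4-(TBSO)oxolan-2-one | CC(C)(C)[Si](C)(C)O[C@H]1[C@H](C/C=C(\C)CC/C=C(\C)CCC=C(C)C)C(=O)OC1 | intermediate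
5 | Weinreb amide, primary alcohol | CON(C)C(=O)[C@@H](C/C=C(\C)CC/C=C(\C)CCC=C(C)C)[C@@H](CO)O[Si](C)(C)C(C)(C)C | intermediate
6 | α-silyloxy aldehyde | CON(C)C(=O)[C@@H](C/C=C(\C)CC/C=C(\C)CCC=C(C)C)[C@@H](C=O)O[Si](C)(C)C(C)(C)C | intermediate
7 | isopropenylmagnesium bromide | C=C(C)[Mg]Br | starting material
8 | anti-allylic alcohol | CON(C)C(=O)[C@@H](C/C=C(\C)CC/C=C(\C)CCC=C(C)C)[C@@H]([C@H](O)C(C)=C)O[Si](C)(C)C(C)(C)C | intermediate
9 | vinylmagnesium bromide | C=C[Mg]Br | starting material
10 | vinyl ketone | C=CC(=O)[C@@H](C/C=C(\C)CC/C=C(\C)CCC=C(C)C)[C@@H]([C@H](O)C(C)=C)O[Si](C)(C)C(C)(C)C | intermediate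
11 | 4-hydroxy-5-OTBS cyclohexenone | O[C@@H]1C(C)=CC(=O)[C@@H](C/C=C(\C)CC/C=C(\C)CCC=C(C)C)[C@@H]1O[Si](C)(C)C(C)(C)C | intermediate
12 | 4,5-dihydroxy cyclohexenone | O[C@@H]1C(C)=CC(=O)[C@@H](C/C=C(\C)CC/C=C(\C)CCC=C(C)C)[C@@H]1O | intermediate
13 | epoxy-enol | O[C@@H]1C(C)=CC(=O)[C@]2(C/C=C(\C)CC/C=C(\C)CCC=C(C)C)O[C@H]12 | intermediate
14 | target | CC(=O)O[C@@H]1C(C)=CC(=O)[C@]2(C/C=C(\C)CC/C=C(\C)CCC=C(C)C)O[C@H]12 | target

## Totals
Total step count: 10. Longest linear sequence: 10.

## Three steps most likely to fail
1. **Step 9 (proposed new electrochemical epoxide closure).** Risks are dehydration to a dienone, epimerisation at C-4 through γ-enolisation, and iodination of the farnesyl alkenes. Fallback using known chemistry: treat **12** with TMSOTf/Et3N to make the bis-TMS ether and silyl dienol ether, brominate with NBS at −78 °C, then close with K2CO3/MeOH (classical halohydrin Darzens-type closure).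
2. **Step 5 (Felkin diastereoselectivity).** The anti isomer may be only a minor product. Fallback: use the C-5 PMB ether so that Mg-chelation gives the syn alcohol, then invert C-4 with Mitsunobu (p-nitrobenzoic acid, DEAD, PPh3) and methanolysis.
3. **Step 7 (RCM of a 1,1-disubstituted alkene with a vinyl ketone in the presence of the farnesyl alkenes).** Fallback: add 1-ethoxyvinyllithium instead of isopropenyl and MeMgBr instead of vinyl to give a 2,6-diketone, then close the ring by intramolecular aldol condensation (KOH, MeOH).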